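**Retrosynthetic overview**
- Target ⇒ phenol desilylation, C10 tigloylation and MOM removal ⇒ late esterification of a bicyclic dauc-8-ene-4,6-diol (21 non-hydrogen atoms) with 4-(TBSO)benzoyl chloride (17 non-hydrogen atoms).
- Seven-membered ring ⇒ ring-closing metathesis (C8=C9) of a diene made by double methylenation of a keto aldehyde.
- C4 carbinol ⇒ Markovnikov hydration of a 4-isopropylcyclopent-3-ene, itself from the enol triflate of a cyclopentenone; C5–C6 ⇒ anti aldol with a masked 3-oxobutanal.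
- C1/C10 ⇒ Ireland–Claisen rearrangement of (S)-3-methylcyclopent-2-enyl MOM-glycolate (chirality from a CBS reduction), then allylic oxidation to the 4,4-disubstituted cyclopentenone.
- Ring order: the five-membered ring comes from 3-methylcyclopent-2-enone; the seven-membered ring is closed last by metathesis.

Assumption: positions are cited in daucane numbering (C1 = ring-fusion carbon with CH3, C4 = carbinol carbon with isopropyl, C5 = ring-fusion CH, C6 = aroyloxy carbon, C8 = CH3-bearing alkene carbon, C10 = tigloyloxy carbon).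

**Fragment syntheses**

Step 1
Reactants: 1 glycolic acid
Product: 3 2-(methoxymethoxy)acetic acid, via methoxymethyl ester 2 (not isolated)
Conditions: MOMCl (2.4 equiv), iPr2NEt, CH2Cl2, 0 → 23 °C; then LiOH, THF/H2O, 0 °C; HCl to pH 3
Reagents that add atoms: chloromethyl methyl ether COCCl; lithium hydroxide [Li+].[OH-]
Why: Double O-alkylation followed by saponification, which cleaves only the acyl–O bond of the MOM ester and leaves the MOM ether.

Step 2
Reactants: 4 methyl acetoacetate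
Product: 5 methyl 2-(2-methyl-1,3-dioxolan-2-yl)acetate
Conditions: HOCH2CH2OH, TsOH (cat.), PhMe, reflux, Dean–Stark
Reagents that add atoms: ethylene glycol OCCO
Why: Acid-catalysed ketalisation of the ketone carbonyl, driven by azeotropic removal of water.

Step 3
Reactants: 5 methyl 2-(2-methyl-1,3-dioxolan-2-yl)acetate
Product: 6 2-(2-methyl-1,3-dioxolan-2-yl)ethan-1-ol
Conditions: LiAlH4, Et2O, 0 °C
Reagents that add atoms: none
Why: Hydride reduction of the ester; the ketal is inert to LiAlH4.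

Step 4
Reactants: 6 2-(2-methyl-1,3-dioxolan-2-yl)ethan-1-ol
Product: 7 2-(2-methyl-1,3-dioxolan-2-yl)acetaldehyde
Conditions: TEMPO (cat.), PhI(OAc)2, CH2Cl2, 23 °C
Reagents that add atoms: none
Why: Oxoammonium (TEMPO) oxidation stops at the aldehyde under near-neutral conditions that spare the ketal; 7 is used at once.

Step 5
Reactants: 8 4-bromophenol
Product: 9 (4-bromophenoxy)(tert-butyl)dimethylsilane
Conditions: TBSCl, imidazole, DMF, 23 °C
Reagents that add atoms: tert-butyldimethylsilyl chloride CC(C)(C)[Si](C)(C)Cl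
Why: Standard O-silylation of the phenol.

Step 6
Reactants: 9 (4-bromophenoxy)(tert-butyl)dimethylsilane
Product: 11 4-[(tert-butyldimethylsilyl)oxy]benzoic acid, via aryllithium 10 (not isolated)
Conditions: n-BuLi, THF, −78 °C; CO2; 1 M HCl to pH 4
Reagents that add atoms: carbon dioxide O=C=O
Why: Bromine–lithium exchange and carboxylation; the para-lithio species cannot undergo O→C silyl migration.

Step 7
Reactants: 11 4-[(tert-butyldimethylsilyl)oxy]benzoic acid
Product: 12 4-[(tert-butyldimethylsilyl)oxy]benzoyl chloride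
Conditions: (COCl)2, DMF (cat.), CH2Cl2, 0 → 23 °C
Reagents that add atoms: oxalyl chloride O=C(Cl)C(=O)Cl
Why: Vilsmeier-catalysed acid chloride formation; the aryl silyl ether tolerates the HCl released.

Step 8
Reactants: 13 tiglic acid
Product: 14 tigloyl chloride
Conditions: (COCl)2, DMF (cat.), CH2Cl2, 0 → 23 °C
Reagents that add atoms: oxalyl chloride O=C(Cl)C(=O)Cl
Why: Acid chloride formation under mild conditions that keep the thermodynamically preferred (E) geometry.

**Main line**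

Step 9
Reactants: 15 3-methylcyclopent-2-en-1-one
Product: 16 (S)-3-methylcyclopent-2-en-1-ol
Conditions: (R)-1-methyl-3,3-diphenyltetrahydro-1H,3H-pyrrolo[1,2-c][1,3,2]oxazaborole (10 mol %), BH3·SMe2, THF, −20 °C; MeOH
Reagents that add atoms: none
Why: Corey–Bakshi–Shibata reduction; the alkenyl carbon acts as the large group, so the (R)-catalyst gives the (S)-carbinol (about 90% ee expected).

Step 10
Reactants: 16 (S)-3-methylcyclopent-2-en-1-ol; 3 2-(methoxymethoxy)acetic acid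
Product: 17 (1S)-3-methylcyclopent-2-en-1-yl (methoxymethoxy)acetate
Conditions: DCC, DMAP (cat.), CH2Cl2, 0 °C
Reagents that add atoms: none
Why: Steglich esterification under neutral conditions that avoid ionisation of the allylic C–O bond.

Step 11
Reactants: 17 (1S)-3-methylcyclopent-2-en-1-yl (methoxymethoxy)acetate
Product: 21 methyl (2S)-(methoxymethoxy)[(1R)-1-methylcyclopent-2-en-1-yl]acetate, via silyl ketene acetal 18 (not isolated), via trimethylsilyl ester 19 (not isolated), via carboxylic acid 20 (not isolated)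
Conditions: LiN(SiMe3)2, Me3SiCl, Et3N, THF, −78 → 55 °C; 1 M HCl; then Me3SiCHN2, PhMe/MeOH, 0 °C
Reagents that add atoms: (trimethylsilyl)diazomethane C[Si](C)(C)C=[N+]=[N-]
Why: Ireland–Claisen rearrangement: suprafacial transfer from the carbinol centre sets quaternary C1, and the chelated (Z)-ketene acetal reacting through the boat-like transition state usual for cycloalkenyl esters sets C10.

Step 12
Reactants: 21 methyl (2S)-(methoxymethoxy)[(1R)-1-methylcyclopent-2-en-1-yl]acetate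
Product: 22 methyl (2S)-(methoxymethoxy)[(1R)-1-methyl-4-oxocyclopent-2-en-1-yl]acetate
Conditions: CrO3, 3,5-dimethylpyrazole, CH2Cl2, −20 °C
Reagents that add atoms: chromium trioxide O=[Cr](=O)=O
Why: Allylic oxidation of the only allylic CH2; the other allyl terminus is neopentylic, so the carbonyl is placed at C4.

Step 13
Reactants: 22 methyl (2S)-(methoxymethoxy)[(1R)-1-methyl-4-oxocyclopent-2-en-1-yl]acetate; 7 2-(2-methyl-1,3-dioxolan-2-yl)acetaldehyde
Product: 25 methyl (2S)-(methoxymethoxy)[(1S,5S)-1-methyl-5-{(1S)-2-(2-methyl-1,3-dioxolan-2-yl)-1-[(triethylsilyl)oxy]ethyl}-4-oxocyclopent-2-en-1-yl]acetate, via lithium dienolate 23 (not isolated), via lithium aldolate 24 (not isolated)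
Conditions: LiN(iPr)2, THF, −78 °C; 7; then Et3SiCl, DMPU, −78 → −30 °C
Reagents that add atoms: chlorotriethylsilane CC[Si](Cl)(CC)CC
Why: Kinetic aldol addition: only C5 can be deprotonated (C1 is quaternary), the aldehyde approaches anti to the bulky C1 side chain (setting C5), and the ring-locked (E)-enolate in a Zimmerman–Traxler transition state gives the anti aldol (setting C6).

Step 14
Reactants: 25 (TES aldol enone)
Product: 27 methyl (2S)-(methoxymethoxy)[(1S,5S)-1-methyl-5-{(1S)-2-(2-methyl-1,3-dioxolan-2-yl)-1-[(triethylsilyl)oxy]ethyl}-4-{[(trifluoromethyl)sulfonyl]oxy}cyclopent-3-en-1-yl]acetate, via silyl enol ether 26 (not isolated)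
Conditions: [(Ph3P)CuH]6 (5 mol % Cu), PhMe2SiH, PhMe, 23 °C; then PhNTf2, CsF, DME, 23 °C
Reagents that add atoms: N-phenylbis(trifluoromethanesulfonimide) O=S(=O)(N(c1ccccc1)S(=O)(=O)C(F)(F)F)C(F)(F)F
Why: Copper hydride 1,4-hydrosilylation gives the C3=C4 silyl enol ether regiospecifically, and fluoride-triggered triflation with PhNTf2 keeps that regiochemistry.

Step 15
Reactants: 27 (enol triflate)
Product: 28 methyl (2S)-(methoxymethoxy)[(1S,5S)-1-methyl-5-{(1S)-2-(2-methyl-1,3-dioxolan-2-yl)-1-[(triethylsilyl)oxy]ethyl}-4-(propan-2-yl)cyclopent-3-en-1-yl]acetate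
Conditions: iPrMgBr, Fe(acac)3 (5 mol %), THF/NMP, −30 °C
Reagents that add atoms: isopropylmagnesium bromide CC(C)[Mg]Br
Why: Iron-catalysed Kochi–Fürstner cross-coupling of an alkenyl triflate with a secondary alkyl Grignard reagent is faster than attack on the ester at −30 °C.

Step 16
Reactants: 28 (isopropylcyclopentene)
Product: 29 methyl (2S)-[(1S,2S,3S)-3-hydroxy-1-methyl-2-{(1S)-2-(2-methyl-1,3-dioxolan-2-yl)-1-[(triethylsilyl)oxy]ethyl}-3-(propan-2-yl)cyclopentyl](methoxymethoxy)acetate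
Conditions: Co(acac)2 (20 mol %), PhSiH3, O2 (1 atm), THF, 23 °C
Reagents that add atoms: dioxygen O=O
Why: Mukaiyama hydration: hydrogen-atom transfer to C3 gives the tertiary C4 radical, which is trapped by O2 on the face opposite the adjacent C5 side chain, so OH is cis to H5 and isopropyl cis to the C5 arm.

Step 17
Reactants: 29 (tertiary alcohol ester)
Product: 31 (2S)-{(1S,2S,3S)-3-hydroxy-2-[(1S)-1-hydroxy-3-oxobutyl]-1-methyl-3-(propan-2-yl)cyclopentyl}(methoxymethoxy)acetaldehyde, via aldehyde 30 (not isolated)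
Conditions: iBu2AlH, CH2Cl2, −78 °C; MeOH; then 1 M HCl, THF, 23 °C
Reagents that add atoms: water O
Why: Partial reduction of the α-alkoxy ester through a chelated aluminium hemiacetal, then mild acid hydrolysis of the dioxolane and the triethylsilyl ether while the MOM ether survives; 31 equilibrates with its lactols and is used crude.

Step 18
Reactants: 31 (hydroxy keto aldehyde)
Product: 32 (1S,2S,3S)-2-[(1S)-1-hydroxy-3-methylbut-3-en-1-yl]-3-[(1R)-1-(methoxymethoxy)prop-2-en-1-yl]-3-methyl-1-(propan-2-yl)cyclopentan-1-ol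
Conditions: Ph3PCH3Br, KOtBu, THF, 0 → 23 °C
Reagents that add atoms: methyltriphenylphosphonium bromide C[P+](c1ccccc1)(c1ccccc1)c1ccccc1.[Br-]
Why: Double Wittig methylenation of the aldehyde (through its open form) and the methyl ketone with excess preformed ylide, which is too weakly basic to deprotonate the alcohols.

Step 19
Reactants: 32 (diene diol)
Product: 33 (1S,4S,5S,6S,10R)-10-(methoxymethoxy)dauc-8-ene-4,6-diol
Conditions: second-generation Grubbs catalyst RuCl2(=CHPh)(PCy3)(H2IMes) (5 mol %), CH2Cl2 (2 mM), 40 °C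
Reagents that add atoms: none
Why: Ring-closing metathesis of the vinyl and 2-methylallyl groups held trans on the cyclopentane closes the trans-fused cycloheptene with the trisubstituted C8=C9 bond.

Step 20
Reactants: 33 (bicyclic diol); 12 4-[(tert-butyldimethylsilyl)oxy]benzoyl chloride
Product: 34 (1S,4S,5S,6S,10R)-4-hydroxy-10-(methoxymethoxy)dauc-8-en-6-yl 4-[(tert-butyldimethylsilyl)oxy]benzoate
Conditions: DMAP, Et3N, CH2Cl2, 0 → 23 °C
Reagents that add atoms: none
Why: DMAP-catalysed acylation joins the two fragments at the only secondary hydroxyl (C6); the tertiary C4–OH does not react.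

Step 21
Reactants: 34 (MOM ether aryl ester)
Product: 35 (1S,4S,5S,6S,10R)-4,10-dihydroxydauc-8-en-6-yl 4-[(tert-butyldimethylsilyl)oxy]benzoate
Conditions: ZnBr2, n-PrSH, CH2Cl2, 0 °C
Reagents that add atoms: none
Why: Lewis acid-assisted thiolysis of the MOM acetal is fast and spares the aryl silyl ether, the ester and the tertiary alcohol.

Step 22
Reactants: 35 (C10 alcohol); 14 tigloyl chloride
Product: 36 (1S,4S,5S,6S,10R)-4-hydroxy-10-[(E)-2-methylbut-2-enoyloxy]dauc-8-en-6-yl 4-[(tert-butyldimethylsilyl)oxy]benzoate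
Conditions: DMAP, Et3N, CH2Cl2, 0 → 40 °C
Reagents that add atoms: none
Why: Acyl transfer via the acylpyridinium to the hindered allylic C10–OH, with retention at C10 and no acylation of the tertiary C4–OH.

Step 23
Reactants: 36 (silyl-protected diester)
Product: 37 (1S,4S,5S,6S,10R)-4-hydroxy-10-[(E)-2-methylbut-2-enoyloxy]dauc-8-en-6-yl 4-hydroxybenzoate (CNP0273650.6)
Conditions: Bu4NF, AcOH, THF, 0 °C
Reagents that add atoms: none
Why: Buffered fluoride cleaves the aryl silyl ether within minutes without touching either ester.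

**Compound list**
1 | glycolic acid | OCC(=O)O | starting material
2 | methoxymethyl 2-(methoxymethoxy)acetate | COCOCC(=O)OCOC | intermediate
3 | 2-(methoxymethoxy)acetic acid | COCOCC(=O)O | intermediate
4 | methyl acetoacetate | COC(=O)CC(C)=O | starting material
5 | methyl 2-(2-methyl-1,3-dioxolan-2-yl)acetate | COC(=O)CC1(C)OCCO1 | intermediate
6 | 2-(2-methyl-1,3-dioxolan-2-yl)ethan-1-ol | OCCC1(C)OCCO1 | intermediate
7 | 2-(2-methyl-1,3-dioxolan-2-yl)acetaldehyde | O=CCC1(C)OCCO1 | intermediate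
8 | 4-bromophenol | Oc1ccc(Br)cc1 | starting material
9 | (4-bromophenoxy)(tert-butyl)dimethylsilane | CC(C)(C)[Si](C)(C)Oc1ccc(Br)cc1 | intermediate
10 | {4-[(tert-butyldimethylsilyl)oxy]phenyl}lithium | [Li]c1ccc(O[Si](C)(C)C(C)(C)C)cc1 | intermediate
11 | 4-[(tert-butyldimethylsilyl)oxy]benzoic acid | CC(C)(C)[Si](C)(C)Oc1ccc(C(=O)O)cc1 | intermediate
12 | 4-[(tert-butyldimethylsilyl)oxy]benzoyl chloride | CC(C)(C)[Si](C)(C)Oc1ccc(C(=O)Cl)cc1 | intermediate
13 | tiglic acid, (E)-2-methylbut-2-enoic acid | C/C=C(\C)C(=O)O | starting material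
14 | tigloyl chloride, (E)-2-methylbut-2-enoyl chloride | C/C=C(\C)C(=O)Cl | intermediate
15 | 3-methylcyclopent-2-en-1-one | CC1=CC(=O)CC1 | starting material
16 | (S)-3-methylcyclopent-2-en-1-ol | O[C@@H]1C=C(C)CC1 | intermediate
17 | (1S)-3-methylcyclopent-2-en-1-yl (methoxymethoxy)acetate | COCOCC(=O)O[C@@H]1C=C(C)CC1 | intermediate
18 | (Z)-O-trimethylsilyl ketene acetal of 17 (OMOM cis to OSiMe3) | COCO/C=C(\O[Si](C)(C)C)O[C@@H]1C=C(C)CC1 | intermediate
19 | trimethylsilyl (2S)-(methoxymethoxy)[(1R)-1-methylcyclopent-2-en-1-yl]acetate | C[Si](C)(C)OC(=O)[C@@H](OCOC)[C@@]1(C)C=CCC1 | intermediate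
20 | (2S)-(methoxymethoxy)[(1R)-1-methylcyclopent-2-en-1-yl]acetic acid | OC(=O)[C@@H](OCOC)[C@@]1(C)C=CCC1 | intermediate
21 | methyl (2S)-(methoxymethoxy)[(1R)-1-methylcyclopent-2-en-1-yl]acetate | COC(=O)[C@@H](OCOC)[C@@]1(C)C=CCC1 | intermediate
22 | methyl (2S)-(methoxymethoxy)[(1R)-1-methyl-4-oxocyclopent-2-en-1-yl]acetate | COC(=O)[C@@H](OCOC)[C@@]1(C)C=CC(=O)C1 | intermediate
23 | lithium cross-conjugated dienolate of 22 (O–Li at C4, C4=C5) | COC(=O)[C@@H](OCOC)[C@@]1(C)C=CC(O[Li])=C1 | intermediate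
24 | lithium aldolate (C6–OLi analogue of 25) | COC(=O)[C@@H](OCOC)[C@@]1(C)C=CC(=O)[C@@H]1[C@@H](O[Li])CC2(C)OCCO2 | intermediate
25 | methyl (2S)-(methoxymethoxy)[(1S,5S)-1-methyl-5-{(1S)-2-(2-methyl-1,3-dioxolan-2-yl)-1-[(triethylsilyl)oxy]ethyl}-4-oxocyclopent-2-en-1-yl]acetate | COC(=O)[C@@H](OCOC)[C@@]1(C)C=CC(=O)[C@@H]1[C@@H](O[Si](CC)(CC)CC)CC2(C)OCCO2 | intermediate
26 | dimethyl(phenyl)silyl enol ether (C3=C4–OSiMe2Ph) of the 2,3-dihydro derivative of 25 | COC(=O)[C@@H](OCOC)[C@@]1(C)CC=C(O[Si](C)(C)c2ccccc2)[C@@H]1[C@@H](O[Si](CC)(CC)CC)CC3(C)OCCO3 | intermediate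
27 | methyl (2S)-(methoxymethoxy)[(1S,5S)-1-methyl-5-{(1S)-2-(2-methyl-1,3-dioxolan-2-yl)-1-[(triethylsilyl)oxy]ethyl}-4-{[(trifluoromethyl)sulfonyl]oxy}cyclopent-3-en-1-yl]acetate | COC(=O)[C@@H](OCOC)[C@@]1(C)CC=C(OS(=O)(=O)C(F)(F)F)[C@@H]1[C@@H](O[Si](CC)(CC)CC)CC2(C)OCCO2 | intermediate
28 | methyl (2S)-(methoxymethoxy)[(1S,5S)-1-methyl-5-{(1S)-2-(2-methyl-1,3-dioxolan-2-yl)-1-[(triethylsilyl)oxy]ethyl}-4-(propan-2-yl)cyclopent-3-en-1-yl]acetate | COC(=O)[C@@H](OCOC)[C@@]1(C)CC=C(C(C)C)[C@@H]1[C@@H](O[Si](CC)(CC)CC)CC2(C)OCCO2 | intermediate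
29 | methyl (2S)-[(1S,2S,3S)-3-hydroxy-1-methyl-2-{(1S)-2-(2-methyl-1,3-dioxolan-2-yl)-1-[(triethylsilyl)oxy]ethyl}-3-(propan-2-yl)cyclopentyl](methoxymethoxy)acetate | COC(=O)[C@@H](OCOC)[C@@]1(C)CC[C@](O)(C(C)C)[C@@H]1[C@@H](O[Si](CC)(CC)CC)CC2(C)OCCO2 | intermediate
30 | (2S)-[(1S,2S,3S)-3-hydroxy-1-methyl-2-{(1S)-2-(2-methyl-1,3-dioxolan-2-yl)-1-[(triethylsilyl)oxy]ethyl}-3-(propan-2-yl)cyclopentyl](methoxymethoxy)acetaldehyde | O=C[C@@H](OCOC)[C@@]1(C)CC[C@](O)(C(C)C)[C@@H]1[C@@H](O[Si](CC)(CC)CC)CC2(C)OCCO2 | intermediate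
31 | (2S)-{(1S,2S,3S)-3-hydroxy-2-[(1S)-1-hydroxy-3-oxobutyl]-1-methyl-3-(propan-2-yl)cyclopentyl}(methoxymethoxy)acetaldehyde | O=C[C@@H](OCOC)[C@@]1(C)CC[C@](O)(C(C)C)[C@@H]1[C@@H](O)CC(C)=O | intermediate
32 | (1S,2S,3S)-2-[(1S)-1-hydroxy-3-methylbut-3-en-1-yl]-3-[(1R)-1-(methoxymethoxy)prop-2-en-1-yl]-3-methyl-1-(propan-2-yl)cyclopentan-1-ol | C=C[C@@H](OCOC)[C@@]1(C)CC[C@](O)(C(C)C)[C@@H]1[C@@H](O)CC(C)=C | intermediate
33 | (1S,4S,5S,6S,10R)-10-(methoxymethoxy)dauc-8-ene-4,6-diol (trans-fused) | COCO[C@@H]1C=C(C)C[C@H](O)[C@@H]2[C@]1(C)CC[C@]2(O)C(C)C | intermediate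
34 | (1S,4S,5S,6S,10R)-4-hydroxy-10-(methoxymethoxy)dauc-8-en-6-yl 4-[(tert-butyldimethylsilyl)oxy]benzoate | COCO[C@@H]1C=C(C)C[C@H](OC(=O)c2ccc(O[Si](C)(C)C(C)(C)C)cc2)[C@@H]2[C@]1(C)CC[C@]2(O)C(C)C | intermediate
35 | (1S,4S,5S,6S,10R)-4,10-dihydroxydauc-8-en-6-yl 4-[(tert-butyldimethylsilyl)oxy]benzoate | O[C@@H]1C=C(C)C[C@H](OC(=O)c2ccc(O[Si](C)(C)C(C)(C)C)cc2)[C@@H]2[C@]1(C)CC[C@]2(O)C(C)C | intermediate
36 | (1S,4S,5S,6S,10R)-4-hydroxy-10-[(E)-2-methylbut-2-enoyloxy]dauc-8-en-6-yl 4-[(tert-butyldimethylsilyl)oxy]benzoate | C/C=C(\C)C(=O)O[C@@H]1C=C(C)C[C@H](OC(=O)c2ccc(O[Si](C)(C)C(C)(C)C)cc2)[C@@H]2[C@]1(C)CC[C@]2(O)C(C)C | intermediate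
37 | (1S,4S,5S,6S,10R)-4-hydroxy-10-[(E)-2-methylbut-2-enoyloxy]dauc-8-en-6-yl 4-hydroxybenzoate | C/C=C(\C)C(=O)O[C@@H]1C=C(C)C[C@H](OC(=O)c2ccc(O)cc2)[C@@H]2[C@]1(C)CC[C@]2(O)C(C)C | target

**Step count**
- Total: 23 steps.
- Longest linear sequence: 15 steps (15 → 37 through steps 9–23; equally 1 → 37 through step 1 and steps 10–23).

**Three steps most likely to fail**

Step 11 (Ireland–Claisen). The C10 configuration rests on a chelated (Z)-ketene acetal and a boat-like transition state while a quaternary carbon is formed, so the diastereomer ratio may be poor. Fallback: from 16, a Johnson–Claisen rearrangement (MeC(OMe)3, EtCO2H cat., 140 °C) sets only C1 and gives methyl 2-[(1S)-1-methylcyclopent-2-en-1-yl]acetate F1. Enolisation with KN(SiMe3)2 and reagent-controlled hydroxylation with the matched enantiomer of Davis' (camphorsulfonyl)oxaziridine gives methyl (2S)-hydroxy[(1R)-1-methylcyclopent-2-en-1-yl]acetate F2. MOMCl/iPr2NEt then returns to 21.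

Step 16 (Mukaiyama hydration). Face selectivity at C4 and competing reduction to the alkane are uncertain. Fallback: from 28, mCPBA (NaHCO3, CH2Cl2, 0 °C) epoxidises the trisubstituted alkene on the face opposite the C5 side chain to give the 3,4-epoxide of 28 F3. LiBHEt3 (THF, 0 → 23 °C) opens it by SN2 attack at the secondary C3 and also reduces the ester, giving the C9 primary alcohol (C4,C9-diol) F4. TEMPO/PhI(OAc)2 oxidises only the primary alcohol and returns to 30, which continues with the HCl stage of step 17.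

Step 18 (double Wittig). The free β-hydroxy ketone can undergo retro-aldol cleavage or dehydration, and the lactol may react slowly. Fallback: from 30 (isolated after a neutral work-up), Ph3P=CH2 methylenates the aldehyde alone to give the C9-vinyl ketal silyl ether F5. 1 M HCl/THF removes the ketal and the silyl ether to give the C9-vinyl β-hydroxy ketone F6. Non-basic Takai–Lombardo methylenation (Zn, CH2Br2, TiCl4, THF) converts the ketone and returns to 32.

**Further compounds**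
F1 | step 11 | methyl 2-[(1S)-1-methylcyclopent-2-en-1-yl]acetate | COC(=O)C[C@@]1(C)C=CCC1
F2 | step 11 | methyl (2S)-hydroxy[(1R)-1-methylcyclopent-2-en-1-yl]acetate | COC(=O)[C@@H](O)[C@@]1(C)C=CCC1
F3 | step 16 | 3,4-epoxide of 28 (oxirane oxygen trans to the C5 side chain) | COC(=O)[C@@H](OCOC)[C@@]1(C)C[C@H]2O[C@@]2(C(C)C)[C@@H]1[C@@H](O[Si](CC)(CC)CC)CC3(C)OCCO3
F4 | step 16 | C9 primary alcohol (C4,C9-diol) corresponding to 29 | OC[C@@H](OCOC)[C@@]1(C)CC[C@](O)(C(C)C)[C@@H]1[C@@H](O[Si](CC)(CC)CC)CC2(C)OCCO2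
F5 | step 18 | C9-vinyl ketal silyl ether (Wittig product of 30) | C=C[C@@H](OCOC)[C@@]1(C)CC[C@](O)(C(C)C)[C@@H]1[C@@H](O[Si](CC)(CC)CC)CC2(C)OCCO2
F6 | step 18 | C9-vinyl β-hydroxy ketone | C=C[C@@H](OCOC)[C@@]1(C)CC[C@](O)(C(C)C)[C@@H]1[C@@H](O)CC(C)=O
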